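The chroman is cut through its benzene ring: C4a–C5 and C8–C8a are the bonds made last. Ring atoms O1–C8a=C4a–C4 are the enol-ether unit of a δ-lactone, so the pyran ring with its C2 quaternary stereocentre and full side chain is completed first and C5–C8 are supplied by a 2-pyrone. In one operation the lactone silyl ketene acetal and 5-bromo-3-methyl-2-pyrone undergo inverse-demand [4+2] addition, lose CO2 and silanol, and deliver the aromatic ring with the methyl on C8 and a bromine on C6 as latent hydroxyl. The precursor is the O-silyl ketene acetal of an (R)-6-methyl-6-alkyl-δ-valerolactone, made from (R)-citronellyl bromide, (S)-3-bromo-2-methylpropan-1-ol and a Sharpless epoxidation.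

Key step: step 16

Remark: chroman numbering (O1, C2–C4, C4a, C5–C8, C8a, side chain C1′–C13′) is used for these atoms in every intermediate; the target is 2R,4′R,8′S (C8′ is S only because the C11′=C12′ alkene raises the C9′ branch in priority), which requires D-(−)-diethyl tartrate in step 10; the tert-butyldimethylsilyl group is kept on the ketene acetal on purpose, because its bulk blocks silyl transfer and desilylation, which would turn C8a into a hemiketal oxide that expels O1.

Step 1
Reactants: 1 coumalic acid (2-oxo-2H-pyran-5-carboxylic acid)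
Product: 2 3,5-dibromo-2H-pyran-2-one
Conditions: NBS (2.5 equiv), LiOAc, MeCN–H2O (9:1), rt
Reagents that add atoms: N-bromosuccinimide, O=C1CCC(=O)N1Br
Why: Bromodecarboxylation at C5 (ipso-substitution of the carboxylate, Hunsdiecker-type) combined with electrophilic bromination at C3 is the established one-pot behaviour of coumalic acid towards NBS in the presence of acetate.

Step 2
Reactants: 2 3,5-dibromo-2H-pyran-2-one
Product: 3 5-bromo-3-methyl-2H-pyran-2-one
Conditions: Me4Sn (1.1 equiv), Pd(PPh3)4 (5 mol %), PhMe, 100 °C, sealed tube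
Reagents that add atoms: tetramethylstannane, C[Sn](C)(C)C
Why: Stille coupling in which zerovalent palladium inserts preferentially into the C3–Br bond next to the carbonyl of this dibromide in a non-polar, copper-free medium (the known site preference of its cross-couplings), so the methyl goes to C3 and the C5 bromine is kept.

Step 3
Reactants: 4 (S)-3-bromo-2-methylpropan-1-ol
Product: 5 (S)-(3-bromo-2-methylpropoxy)(tert-butyl)dimethylsilane
Conditions: TBSCl, imidazole, CH2Cl2, 0 °C → rt
Reagents that add atoms: tert-butyldimethylsilyl chloride, CC(C)(C)[Si](C)(C)Cl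
Why: Imidazole-mediated O-silylation masks the primary hydroxyl against the Grignard reagent of step 4 and does not touch the stereocentre.

Step 4
Reactants: 5 (S)-(3-bromo-2-methylpropoxy)(tert-butyl)dimethylsilane, 6 (R)-citronellyl bromide [(6R)-8-bromo-2,6-dimethyloct-2-ene]
Product: 8 tert-butyldimethyl{[(2R,6S)-2,6,10-trimethylundec-9-en-1-yl]oxy}silane, via citronellylmagnesium bromide 7 (not isolated)
Conditions: 6, Mg, THF, 40 °C; then 5, Li2CuCl4 (3 mol %), THF–NMP, −20 °C → rt
Reagents that add atoms: none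
Why: Copper-catalysed sp3–sp3 cross-coupling of a primary alkylmagnesium bromide with a primary bromide forms C5′–C6′ without involving any bond to a stereocentre, so C4′ (from 5) and C8′ (from 6) are carried over unchanged.

Step 5
Reactants: 8 tert-butyldimethyl{[(2R,6S)-2,6,10-trimethylundec-9-en-1-yl]oxy}silane
Product: 9 (2R,6S)-2,6,10-trimethylundec-9-en-1-ol
Conditions: PPTS (0.2 equiv), MeOH, 40 °C
Reagents that add atoms: none
Why: Acid-catalysed methanolysis cleaves the primary silyl ether, and pyridinium tosylate is too weak an acid to add methanol to the trisubstituted alkene.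

Step 6
Reactants: 9 (2R,6S)-2,6,10-trimethylundec-9-en-1-ol
Product: 10 (2R,6S)-2,6,10-trimethylundec-9-en-1-yl 4-methylbenzenesulfonate
Conditions: TsCl, Et3N, DMAP (cat.), CH2Cl2, 0 °C → rt
Reagents that add atoms: 4-methylbenzenesulfonyl chloride, Cc1ccc(cc1)S(=O)(=O)Cl
Why: Sulfonylation of the primary alcohol turns C3′ into the electrophile for the second copper-catalysed coupling.

Step 7
Reactants: 10 (2R,6S)-2,6,10-trimethylundec-9-en-1-yl 4-methylbenzenesulfonate, 11 (4-bromobut-1-yn-1-yl)trimethylsilane
Product: 13 trimethyl[(6R,10S)-6,10,14-trimethylpentadec-13-en-1-yn-1-yl]silane, via silylbutynylmagnesium bromide 12 (not isolated)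
Conditions: 11, Mg, THF, rt; then 10, Li2CuCl4 (5 mol %), THF, −78 °C → rt
Reagents that add atoms: none
Why: Copper-catalysed substitution of the primary tosylate by the alkylmagnesium bromide (sp3–sp3 cross-coupling) adds C2′, C1′ and the two alkyne carbons, the silyl cap removing the acidic alkyne hydrogen, and substitution at the CH2 next to C4′ cannot epimerise that centre.

Step 8
Reactants: 13 trimethyl[(6R,10S)-6,10,14-trimethylpentadec-13-en-1-yn-1-yl]silane
Product: 14 (6R,10S)-6,10,14-trimethylpentadec-13-en-1-yne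
Conditions: K2CO3, MeOH, rt
Reagents that add atoms: none
Why: Methoxide-induced protodesilylation of the alkynylsilane frees the terminal alkyne needed for carbometallation.

Step 9
Reactants: 14 (6R,10S)-6,10,14-trimethylpentadec-13-en-1-yne
Product: 17 (2E,7R,11S)-3,7,11,15-tetramethylhexadeca-2,14-dien-1-ol, via alkenyldimethylalane 15 (not isolated), via lithium alkenylalanate 16 (not isolated)
Conditions: AlMe3 (2.5 equiv), Cp2ZrCl2 (0.25 equiv), CH2Cl2, 0 °C → rt; evaporate; n-BuLi, THF, −78 °C; (CH2O)n, −78 °C → rt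
Reagents that add atoms: trimethylaluminium, C[Al](C)C; formaldehyde (as paraformaldehyde), C=O
Why: Zirconium-catalysed carboalumination (Negishi carboalumination) adds CH3 and Al syn across the terminal alkyne with Al on the terminal carbon, and the derived alanate is hydroxymethylated with retention, which fixes the E geometry while the isolated trisubstituted alkene stays inert.

Step 10
Reactants: 17 (2E,7R,11S)-3,7,11,15-tetramethylhexadeca-2,14-dien-1-ol
Product: 18 {(2R,3R)-3-methyl-3-[(4R,8S)-4,8,12-trimethyltridec-11-en-1-yl]oxiran-2-yl}methanol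
Conditions: Ti(OiPr)4 (10 mol %), D-(−)-diethyl tartrate (12 mol %), t-BuOOH, 4 Å MS, CH2Cl2, −20 °C
Reagents that add atoms: tert-butyl hydroperoxide, CC(C)(C)OO
Why: Sharpless asymmetric epoxidation, in which the Ti(OiPr)4/D-(−)-diethyl tartrate catalyst binds the allylic alcohol and delivers oxygen to the face that gives the (2R,3R)-epoxide (the mirror image of the L-tartrate outcome for E-3-methylallylic alcohols), so the future C2 is set as R and the remote alkene, which has no directing hydroxyl, is left alone.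

Step 11
Reactants: 18 {(2R,3R)-3-methyl-3-[(4R,8S)-4,8,12-trimethyltridec-11-en-1-yl]oxiran-2-yl}methanol
Product: 19 (3R,7R,11S)-3,7,11,15-tetramethylhexadec-14-ene-1,3-diol
Conditions: NaAlH2(OCH2CH2OMe)2, THF, 0 °C → rt
Reagents that add atoms: none
Why: The aluminate formed at the primary hydroxyl delivers hydride intramolecularly to the adjacent, less substituted epoxide carbon (1,3-diol-selective reductive opening of a 2,3-epoxy alcohol), so the tertiary C–O bond and its R configuration stay intact.

Step 12
Reactants: 19 (3R,7R,11S)-3,7,11,15-tetramethylhexadec-14-ene-1,3-diol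
Product: 20 (3R,7R,11S)-3-hydroxy-3,7,11,15-tetramethylhexadec-14-en-1-yl 4-methylbenzenesulfonate
Conditions: TsCl (1.1 equiv), Et3N, DMAP (cat.), CH2Cl2, 0 °C
Reagents that add atoms: 4-methylbenzenesulfonyl chloride, Cc1ccc(cc1)S(=O)(=O)Cl
Why: Sulfonylation is selective for the primary hydroxyl because the tertiary one is too hindered to react at 0 °C.

Step 13
Reactants: 20 (3R,7R,11S)-3-hydroxy-3,7,11,15-tetramethylhexadec-14-en-1-yl 4-methylbenzenesulfonate
Product: 21 dimethyl 2-[(3R,7R,11S)-3-hydroxy-3,7,11,15-tetramethylhexadec-14-en-1-yl]propanedioate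
Conditions: CH2(CO2Me)2 (3 equiv), NaH (2.5 equiv), NaI (cat.), THF–DMF, 60 °C
Reagents that add atoms: dimethyl malonate, COC(=O)CC(=O)OC
Why: Malonic ester alkylation (SN2 at the primary tosylate by NaCH(CO2Me)2) adds C4a and C8a; the malonate anion is far too weak a base to ionise the tertiary hydroxyl, so oxetane closure is not expected, excess malonate limits dialkylation, and any material that lactonises onto the tertiary hydroxyl converges in step 14.

Step 14
Reactants: 21 dimethyl 2-[(3R,7R,11S)-3-hydroxy-3,7,11,15-tetramethylhexadec-14-en-1-yl]propanedioate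
Product: 24 (6R)-6-methyl-6-[(4R,8S)-4,8,12-trimethyltridec-11-en-1-yl]oxan-2-one, via hydroxy malonic acid 22 (not isolated), via hydroxy acid 23 (not isolated)
Conditions: KOH, MeOH–H2O, 60 °C; aq. HCl to pH 3, 0 °C, extract; xylene, 140 °C
Reagents that add atoms: none
Why: Saponification, thermal decarboxylation of the malonic acid and lactonisation of the δ-hydroxy acid (the endgame of a malonic ester synthesis) close the ring by acyl–oxygen bond formation, so the tertiary C–O bond and the R configuration are retained.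

Step 15
Reactants: 24 (6R)-6-methyl-6-[(4R,8S)-4,8,12-trimethyltridec-11-en-1-yl]oxan-2-one
Product: 26 tert-butyldimethyl({(2R)-2-methyl-2-[(4R,8S)-4,8,12-trimethyltridec-11-en-1-yl]-3,4-dihydro-2H-pyran-6-yl}oxy)silane, via lithium lactone enolate 25 (not isolated)
Conditions: LiN(iPr)2 (1.1 equiv), THF, −78 °C; TBSCl (1.2 equiv), DMPU, −78 °C → rt; pentane, filtration under Ar
Reagents that add atoms: tert-butyldimethylsilyl chloride, CC(C)(C)[Si](C)(C)Cl
Why: Kinetic deprotonation at the only acidic position (the lactone α-CH2) and O-silylation of the lithium enolate by the hard chlorosilane in the presence of DMPU give the cyclic silyl ketene acetal, and filtration from pentane replaces aqueous work-up because the product hydrolyses readily.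

Step 16
Reactants: 26 tert-butyldimethyl({(2R)-2-methyl-2-[(4R,8S)-4,8,12-trimethyltridec-11-en-1-yl]-3,4-dihydro-2H-pyran-6-yl}oxy)silane, 3 5-bromo-3-methyl-2H-pyran-2-one
Product: 29 (2R)-6-bromo-2,8-dimethyl-2-[(4R,8S)-4,8,12-trimethyltridec-11-en-1-yl]-3,4-dihydro-2H-chromene, via bicyclic lactone adduct 27 (not isolated), via silyloxy cyclohexadiene 28 (not isolated)
Conditions: 3 (2.5 equiv), 2,6-di-tert-butyl-4-methylpyridine (0.3 equiv), PhMe, 120 °C, sealed tube
Reagents that add atoms: none
Why: Proposed new method: the electron-rich ketene acetal 26 should add across C3 and C6 of pyrone 3 in an inverse-electron-demand Diels–Alder reaction in which the nucleophilic alkene carbon (future C4a) bonds to the electrophilic pyrone C6 and the acetal carbon (future C8a) to pyrone C3, after which the bridged lactone 27 expels CO2 by retro-[4+2] and diene 28 aromatises by 1,2-loss of tBuMe2SiOH. The closest known reaction type is the cycloaddition–decarboxylation–elimination sequence of 3,5-dibromo-2-pyrone and of coumalate esters with enol ethers and acyclic ketene acetals, which gives aryl ethers with the same orientation; a lactone-derived cyclic silyl ketene acetal has not been used as the 2π partner. The benzene ring is closed by the intermolecular [4+2] annulation itself (C4a–C5 and C8–C8a formed on the C4a=C8a bond of the finished pyran), so no ring closure takes place at C2. No stereocentre that survives is created (the sp3 carbons of 27 and 28 are flattened on aromatisation) and C2, C4′ and C8′ are spectators under neutral heat. Regioselectivity (methyl on C8, bromine on C6) is secured by the polarisation of both partners. The selectivity that must be won is loss of silanolate and not of the ring oxygen O1 from C8a: silanolate is the better nucleofuge by several pK units and O1 the better lone-pair donor to the developing arenium ion, while the bulky silyl group, the aprotic medium and the hindered pyridine buffer suppress desilylation and protonation of O1, the two events that would open the pyran.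

Step 17
Reactants: 29 (2R)-6-bromo-2,8-dimethyl-2-[(4R,8S)-4,8,12-trimethyltridec-11-en-1-yl]-3,4-dihydro-2H-chromene
Product: 30 2-{(2R)-2,8-dimethyl-2-[(4R,8S)-4,8,12-trimethyltridec-11-en-1-yl]-3,4-dihydro-2H-chromen-6-yl}-4,4,5,5-tetramethyl-1,3,2-dioxaborolane
Conditions: B2pin2 (1.5 equiv), Pd(dppf)Cl2 (5 mol %), KOAc (3 equiv), 1,4-dioxane, 90 °C
Reagents that add atoms: bis(pinacolato)diboron, CC1(C)OB(OC1(C)C)B1OC(C)(C)C(C)(C)O1
Why: Miyaura borylation (oxidative addition of the aryl bromide, acetate-assisted transmetallation with B2pin2, reductive elimination) replaces C6–Br by C6–B, and the chroman ether and the trisubstituted alkene are inert to these conditions.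

Step 18
Reactants: 30 2-{(2R)-2,8-dimethyl-2-[(4R,8S)-4,8,12-trimethyltridec-11-en-1-yl]-3,4-dihydro-2H-chromen-6-yl}-4,4,5,5-tetramethyl-1,3,2-dioxaborolane
Product: 31 (2R)-2,8-dimethyl-2-[(4R,8S)-4,8,12-trimethyltridec-11-en-1-yl]-3,4-dihydro-2H-chromen-6-ol (target)
Conditions: NaBO3·4H2O (3 equiv), THF–H2O (1:1), rt, Ar
Reagents that add atoms: sodium perborate, [Na+].[Na+].O[B-]1(O)OO[B-](O)(O)OO1
Why: Perborate adds to boron and the aryl group migrates to oxygen (oxidative C–B to C–O conversion) before hydrolysis frees the phenol; this nucleophilic oxidant does not epoxidise the isolated alkene, and exclusion of air protects the electron-rich chromanol.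

Compound list
1 | coumalic acid (2-oxo-2H-pyran-5-carboxylic acid) | O=C(O)c1ccc(=O)oc1 | starting material
2 | 3,5-dibromo-2H-pyran-2-one | O=c1occ(Br)cc1Br | intermediate
3 | 5-bromo-3-methyl-2H-pyran-2-one | Cc1cc(Br)coc1=O | intermediate
4 | (S)-3-bromo-2-methylpropan-1-ol | BrC[C@@H](C)CO | starting material
5 | (S)-(3-bromo-2-methylpropoxy)(tert-butyl)dimethylsilane | BrC[C@@H](C)CO[Si](C)(C)C(C)(C)C | intermediate
6 | (R)-citronellyl bromide, (6R)-8-bromo-2,6-dimethyloct-2-ene | CC(C)=CCC[C@@H](C)CCBr | starting material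
7 | citronellylmagnesium bromide, [(3R)-3,7-dimethyloct-6-en-1-yl]magnesium bromide | CC(C)=CCC[C@@H](C)CC[Mg]Br | intermediate
8 | tert-butyldimethyl{[(2R,6S)-2,6,10-trimethylundec-9-en-1-yl]oxy}silane | CC(C)=CCC[C@@H](C)CCC[C@@H](C)CO[Si](C)(C)C(C)(C)C | intermediate
9 | (2R,6S)-2,6,10-trimethylundec-9-en-1-ol | CC(C)=CCC[C@@H](C)CCC[C@@H](C)CO | intermediate
10 | (2R,6S)-2,6,10-trimethylundec-9-en-1-yl 4-methylbenzenesulfonate | CC(C)=CCC[C@@H](C)CCC[C@@H](C)COS(=O)(=O)c1ccc(C)cc1 | intermediate
11 | (4-bromobut-1-yn-1-yl)trimethylsilane | C[Si](C)(C)C#CCCBr | starting material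
12 | [4-(trimethylsilyl)but-3-yn-1-yl]magnesium bromide | C[Si](C)(C)C#CCC[Mg]Br | intermediate
13 | trimethyl[(6R,10S)-6,10,14-trimethylpentadec-13-en-1-yn-1-yl]silane | CC(C)=CCC[C@@H](C)CCC[C@@H](C)CCCC#C[Si](C)(C)C | intermediate
14 | (6R,10S)-6,10,14-trimethylpentadec-13-en-1-yne | CC(C)=CCC[C@@H](C)CCC[C@@H](C)CCCC#C | intermediate
15 | dimethyl[(1E,6R,10S)-2,6,10,14-tetramethylpentadeca-1,13-dien-1-yl]alumane | CC(C)=CCC[C@@H](C)CCC[C@@H](C)CCC/C(C)=C/[Al](C)C | intermediate
16 | lithium butyldimethyl[(1E,6R,10S)-2,6,10,14-tetramethylpentadeca-1,13-dien-1-yl]aluminate | CC(C)=CCC[C@@H](C)CCC[C@@H](C)CCC/C(C)=C/[Al-](C)(C)CCCC.[Li+] | intermediate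
17 | (2E,7R,11S)-3,7,11,15-tetramethylhexadeca-2,14-dien-1-ol | CC(C)=CCC[C@@H](C)CCC[C@@H](C)CCC/C(C)=C/CO | intermediate
18 | {(2R,3R)-3-methyl-3-[(4R,8S)-4,8,12-trimethyltridec-11-en-1-yl]oxiran-2-yl}methanol | CC(C)=CCC[C@@H](C)CCC[C@@H](C)CCC[C@@]1(C)O[C@@H]1CO | intermediate
19 | (3R,7R,11S)-3,7,11,15-tetramethylhexadec-14-ene-1,3-diol | CC(C)=CCC[C@@H](C)CCC[C@@H](C)CCC[C@](O)(C)CCO | intermediate
20 | (3R,7R,11S)-3-hydroxy-3,7,11,15-tetramethylhexadec-14-en-1-yl 4-methylbenzenesulfonate | CC(C)=CCC[C@@H](C)CCC[C@@H](C)CCC[C@](O)(C)CCOS(=O)(=O)c1ccc(C)cc1 | intermediate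
21 | dimethyl 2-[(3R,7R,11S)-3-hydroxy-3,7,11,15-tetramethylhexadec-14-en-1-yl]propanedioate | CC(C)=CCC[C@@H](C)CCC[C@@H](C)CCC[C@](O)(C)CCC(C(=O)OC)C(=O)OC | intermediate
22 | 2-[(3R,7R,11S)-3-hydroxy-3,7,11,15-tetramethylhexadec-14-en-1-yl]propanedioic acid | CC(C)=CCC[C@@H](C)CCC[C@@H](C)CCC[C@](O)(C)CCC(C(=O)O)C(=O)O | intermediate
23 | (5R,9R,13S)-5-hydroxy-5,9,13,17-tetramethyloctadec-16-enoic acid | CC(C)=CCC[C@@H](C)CCC[C@@H](C)CCC[C@](O)(C)CCCC(=O)O | intermediate
24 | (6R)-6-methyl-6-[(4R,8S)-4,8,12-trimethyltridec-11-en-1-yl]oxan-2-one | CC(C)=CCC[C@@H](C)CCC[C@@H](C)CCC[C@]1(C)CCCC(=O)O1 | intermediate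
25 | lithium (2R)-2-methyl-2-[(4R,8S)-4,8,12-trimethyltridec-11-en-1-yl]-3,4-dihydro-2H-pyran-6-olate | CC(C)=CCC[C@@H](C)CCC[C@@H](C)CCC[C@]1(C)CCC=C([O-])O1.[Li+] | intermediate
26 | tert-butyldimethyl({(2R)-2-methyl-2-[(4R,8S)-4,8,12-trimethyltridec-11-en-1-yl]-3,4-dihydro-2H-pyran-6-yl}oxy)silane | CC(C)=CCC[C@@H](C)CCC[C@@H](C)CCC[C@]1(C)CCC=C(O[Si](C)(C)C(C)(C)C)O1 | intermediate
27 | bridged lactone cycloadduct of 26 and 3 (2-oxabicyclo[2.2.2]oct-5-en-3-one fused to the pyran; new sp3 centres unassigned) | CC(C)=CCC[C@@H](C)CCC[C@@H](C)CCC[C@]1(C)CCC2C3OC(=O)C(C)(C=C3Br)C2(O[Si](C)(C)C(C)(C)C)O1 | intermediate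
28 | (2R)-6-bromo-8a-(tert-butyldimethylsilyloxy)-2,8-dimethyl-2-[(4R,8S)-4,8,12-trimethyltridec-11-en-1-yl]-3,4,4a,8a-tetrahydro-2H-chromene (C4a, C8a unassigned) | CC(C)=CCC[C@@H](C)CCC[C@@H](C)CCC[C@]1(C)CCC2C=C(Br)C=C(C)C2(O[Si](C)(C)C(C)(C)C)O1 | intermediate
29 | (2R)-6-bromo-2,8-dimethyl-2-[(4R,8S)-4,8,12-trimethyltridec-11-en-1-yl]-3,4-dihydro-2H-chromene | CC(C)=CCC[C@@H](C)CCC[C@@H](C)CCC[C@]1(C)CCc2cc(Br)cc(C)c2O1 | intermediate
30 | 2-{(2R)-2,8-dimethyl-2-[(4R,8S)-4,8,12-trimethyltridec-11-en-1-yl]-3,4-dihydro-2H-chromen-6-yl}-4,4,5,5-tetramethyl-1,3,2-dioxaborolane | CC(C)=CCC[C@@H](C)CCC[C@@H](C)CCC[C@]1(C)CCc2cc(B3OC(C)(C)C(C)(C)O3)cc(C)c2O1 | intermediate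
31 | (2R)-2,8-dimethyl-2-[(4R,8S)-4,8,12-trimethyltridec-11-en-1-yl]-3,4-dihydro-2H-chromen-6-ol | CC(C)=CCC[C@@H](C)CCC[C@@H](C)CCC[C@]1(C)CCc2cc(O)cc(C)c2O1 | target

Total step count: 18. Longest linear sequence: 16 steps (steps 3–18, from 4 to 31); steps 1–2 form the two-step pyrone branch.

Steps most likely to fail

Step 16. What may go wrong is opening of the pyran during aromatisation (departure of O1 from C8a after desilylation or protonation of O1), or a cycloaddition that is too slow at the methyl-bearing pyrone carbon. The fallback uses known reactions only and reverses the order of ring formation: the arene is bought and the pyran is closed last by aryl–oxygen coupling. It sets out from tosylate 20. Copper-catalysed coupling with (2-chloro-3-methylphenyl)magnesium bromide (from commercial 1-bromo-2-chloro-3-methylbenzene and Mg; 3 equiv, the first equivalent deprotonating the tertiary hydroxyl; Li2CuCl4 cat., THF, −20 °C → rt) should give (3R,7R,11S)-1-(2-chloro-3-methylphenyl)-3,7,11,15-tetramethylhexadec-14-en-3-ol F1. Intramolecular Buchwald–Hartwig etherification (Pd(OAc)2, 2-di-tert-butylphosphino-2′,4′,6′-triisopropylbiphenyl, Cs2CO3, PhMe, 90 °C) forms O1–C8a while the C2–O bond is untouched, and should give (2R)-2,8-dimethyl-2-[(4R,8S)-4,8,12-trimethyltridec-11-en-1-yl]-3,4-dihydro-2H-chromene F2 with C2 retained. Iridium-catalysed C–H borylation ([Ir(OMe)(cod)]2, 4,4′-di-tert-butyl-2,2′-bipyridine, B2pin2, THF, 70 °C) is sterically directed to C6, the only ring C–H with two hydrogen neighbours (C5 lies ortho to C4a, C7 ortho to the C8 methyl). This gives boronate 30, where the route is rejoined before step 18.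

Step 2. What may go wrong is loss of site control in the oxidative addition, so that methyl is transferred to C5 or to both carbons, or methyl transfer from tin so slow that the pyrone decomposes. The fallback makes C3 the only halogen-bearing carbon at the time of methylation. It sets out from acid 1. Fischer esterification (MeOH, H2SO4, reflux) gives methyl coumalate F3. Bromination at C3 (Br2, CH2Cl2, then Et3N) gives methyl 3-bromo-2-oxo-2H-pyran-5-carboxylate F4. Stille methylation of its single C–Br bond (Me4Sn, Pd(PPh3)4, PhMe, 100 °C) gives methyl 3-methyl-2-oxo-2H-pyran-5-carboxylate F5. Acidic ester hydrolysis (aq. HCl, AcOH, 90 °C) gives 3-methyl-2-oxo-2H-pyran-5-carboxylic acid F6. Bromodecarboxylation under the conditions of step 1 with one equivalent of NBS then installs the C5 bromine and comes back to the route at pyrone 3.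

Step 13. What may go wrong is intramolecular attack of the tertiary hydroxyl on the sulfonate (oxetane closure), elimination, or double alkylation of the malonate. The fallback homologates by olefination instead of enolate alkylation. It sets out from diol 19. Selective oxidation of the primary alcohol (TEMPO cat., PhI(OAc)2, CH2Cl2, rt) gives (3R,7R,11S)-3-hydroxy-3,7,11,15-tetramethylhexadec-14-enal F7. Wittig olefination with Ph3P=CHCO2Me (PhMe, rt; neutral, so no retro-aldol) gives methyl (2E,5R,9R,13S)-5-hydroxy-5,9,13,17-tetramethyloctadeca-2,16-dienoate F8. Conjugate reduction with Mg in MeOH, which leaves the isolated trisubstituted alkene alone, gives methyl (5R,9R,13S)-5-hydroxy-5,9,13,17-tetramethyloctadec-16-enoate F9. Warming F9 with catalytic PPTS in PhMe lactonises it to lactone 24, where the route is rejoined at step 15.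

Further compounds
F1 | step 16 | (3R,7R,11S)-1-(2-chloro-3-methylphenyl)-3,7,11,15-tetramethylhexadec-14-en-3-ol | CC(C)=CCC[C@@H](C)CCC[C@@H](C)CCC[C@](O)(C)CCc1cccc(C)c1Cl
F2 | step 16 | (2R)-2,8-dimethyl-2-[(4R,8S)-4,8,12-trimethyltridec-11-en-1-yl]-3,4-dihydro-2H-chromene | CC(C)=CCC[C@@H](C)CCC[C@@H](C)CCC[C@]1(C)CCc2cccc(C)c2O1
F3 | step 2 | methyl coumalate (methyl 2-oxo-2H-pyran-5-carboxylate) | COC(=O)c1ccc(=O)oc1
F4 | step 2 | methyl 3-bromo-2-oxo-2H-pyran-5-carboxylate | COC(=O)c1cc(Br)c(=O)oc1
F5 | step 2 | methyl 3-methyl-2-oxo-2H-pyran-5-carboxylate | COC(=O)c1cc(C)c(=O)oc1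
F6 | step 2 | 3-methyl-2-oxo-2H-pyran-5-carboxylic acid | OC(=O)c1cc(C)c(=O)oc1
F7 | step 13 | (3R,7R,11S)-3-hydroxy-3,7,11,15-tetramethylhexadec-14-enal | CC(C)=CCC[C@@H](C)CCC[C@@H](C)CCC[C@](O)(C)CC=O
F8 | step 13 | methyl (2E,5R,9R,13S)-5-hydroxy-5,9,13,17-tetramethyloctadeca-2,16-dienoate | CC(C)=CCC[C@@H](C)CCC[C@@H](C)CCC[C@](O)(C)C/C=C/C(=O)OC
F9 | step 13 | methyl (5R,9R,13S)-5-hydroxy-5,9,13,17-tetramethyloctadec-16-enoate | CC(C)=CCC[C@@H](C)CCC[C@@H](C)CCC[C@](O)(C)CCCC(=O)OC
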